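The vessel is closed and stirred, with L held at constant pressure above the liquid, and X gives Q, then E.

all flasks: L 3.1 mM (held)

| run | X | remark | time |
|---|---|---|---|
| ash | 21 mM | the very flask that is asked about, followed so far |  |
| oak | 42 mM | run made earlier |  |
| flask | 21 mM |  | 15 d |

ash run (percent of the X charged)

| time / h | E / % | Q / % | X / % |
|---|---|---|---|
| 2.50 | 0.2 | 1.9 | 99.6 |
| 4.00 | 0.3 | 0.6 | 99.4 |
| 5.00 | 0 | 2.1 | 98.7 |
| 8.00 | 0 | 3.3 | 96.9 |
| 12.0 | 0 | 4.9 | 93.9 |
| 20.0 | 2.0 | 9.7 | 89.2 |
| 30.0 | 2.8 | 11.2 | 83.0 |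

oak run (percent of the X charged)

| time / d | E / % | Q / % | X / % |
|---|---|---|---|
| 1.67 | 2.2 | 9.5 | 85.6 |
| 3.00 | 6.0 | 13.7 | 72.6 |
| 5.00 | 10.5 | 15.2 | 59.6 |
| 6.00 | 12.0 | 16.8 | 52.3 |
| 8.00 | 12.6 | 14.3 | 41.9 |
| 10.0 | 12.3 | 13.4 | 31.8 |

(standard deviation of a reading: 0.5 percentage points)

- the numbers in the tables scatter by 0.5 percentage points (one standard deviation)
- at the start none of L is in solution

- time up to 15 d at which E stands highest
- the amount of E, in percent of the X charged, at that time

At first almost nothing moves. None of L is in solution at the start, and after 5.00 h the ash run has lost hardly any X, which I read as the wait for L to dissolve.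

In the middle, X falls steadily, at about 0.119 d⁻¹ in the oak run, which holds twice the X, and at about 0.165 d⁻¹ in the ash run, which is faster. Q leads and E trails: cE/cQ is 0.250 at the last ash reading.

At the end of the oak run, X, Q and E add up to 57.5%, so something unseen is taking material. Now the two ends join. At its top, E is made as fast as it is lost. If E comes from Q and goes back to Q, cE/cQ at the top equals the equilibrium constant of that exchange. This is my top ratio, read from the oak run's last two readings as 0.899. Below it E rises, and above it E falls. In the oak run, E reads level within the scatter from 8.00 d to 10.0 d, so I place its top between those readings, at their midpoint of 9.00 d. Scaling that time by the two rates of X, I put the flask's top near 6.50 d, with E near the oak reading of 12.6%.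

The forecast gives 14.8% at 7.8 d: “E flattens at about 14.5–15% around 8 d”.

The flask gives 12.1% at 6.40 d, earlier than my time by 0.100 d.

    L ⇌ J, rate k1*(csat - [J]) (kL = 2.20 × 10⁻⁵ s⁻¹)
    X + J → Q (k = 0.00230 M⁻¹ s⁻¹)
    J + Q → G (k = 0.00630 M⁻¹ s⁻¹)
    2 J → D (k = 0.00110 M⁻¹ s⁻¹)
    Q ⇌ E (K = 0.910, k = 4.40 × 10⁻⁶ s⁻¹)

At that top the flask holds Q at 13.3%, a ratio of 0.910 against my 0.899. A neighbour flask charged with 5.2 mM of X holds E at 1.07% and Q at 0.373% after 15.0 d. Its ratio of 2.87 is above the top ratio, which reads as past the top. Its E peaked at 10.4% and has fallen to 1.07%.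

The data were generated by integration for substances that don't exist; the scatter is artificial.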